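## Retrosynthetic overview

1. The last C–C bond is C12–C13, made by Negishi sp3–sp2 coupling of the alkylzinc from the silylated labdane-core iodide 26 with the bromovinyl peroxy-lactone 41 (fragment 2); global desilylation then gives the target.
2. Fragment 2: the 1,2-dioxane is closed last by 6-exo SN2 attack of a tertiary hydroperoxide on an (S)-2-bromoallylic mesylate; hydroperoxide and trans-disposed γ-lactone come from anti opening of an (S,S)-epoxide (Shi) by H2O2; the chain comes from alkyne carboalumination plus (S)-2-(1-bromoethenyl)oxirane.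
3. Core: ring B first ((R)-linalool → RCM → 4-silyloxy enone 8; Cu-catalysed vinyl addition and acrolein aldol set C9, C10, C1), then a temporary six-membered lactone C18(=O)–O–C1 (intramolecular HWE), then ring A by a ring-contracting Ireland–Claisen rearrangement (C3–C4 bond, quaternary C4), then hydroboration of C5=C6 (5α-H, 6α-OH).
4. Enabling feature: the quaternary C4 of ring A carries its own carboxyl carbon C18 and lies 1,4 to C1 (C4–C5–C10–C1). C18 and C1 can therefore be tied through an ester oxygen into a δ-lactone that holds a C1-vinyl group (future C2–C3) over C4, while the C6 carbinol is carried as a C5=C6 double bond that makes C6–H the acidic γ-position of that lactone.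
5. Order of ring formation: ring B → temporary δ-lactone → ring A (lactone opened in the same event); separately γ-lactone → 1,2-dioxane.

Key step: step 9

## Remarks on the chemistry (assumptions)

- Labdane numbering is used: ring A = C1–C5, C10; ring B = C5–C10; chain C11, C12, C13(=C16H2), C14 (CH–OO), C15 (CH2); C17 = methyl on C8, C18 = ester carbon (4α), C19 = methyl on C4 (4β), C20 = methyl on C10. The four further carbons are C1′ (CH–O of the γ-lactone), C2′ (C(CH3)–OO), C3′ (CH2), C4′ (lactone C=O).
- The target SMILES is read as a trans-fused γ-lactone/1,2-dioxane (C1′–O and C2′–CH2 trans) with the C14–C13 bond trans to the C1′–O bond; the route is built for exactly this relative configuration.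
- Organoborane intermediates are drawn as the simplest monoalkylboranes; a free hydroxyl present during hydroboration is transiently borylated.
- 2-Bromoacrolein and the L-fructose-derived Shi ketone are taken as purchasable speciality chemicals.

## Route

**Core (steps 1–15)**

Step 1
Reactants: 1 (R)-(−)-linalool
Product: 2 (R)-3,7-dimethyl-3-(triethylsilyloxy)octa-1,6-diene
Conditions: TESOTf, 2,6-lutidine, CH2Cl2, −78 → 0 °C
Reagents that add atoms: triethylsilyl triflate, CC[Si](CC)(CC)OS(=O)(=O)C(F)(F)F
Why: Silyl triflate silylation of the tertiary allylic alcohol is reliable and masks the future C8 hydroxyl with a bulky group that later steers the conjugate addition, the (R)-centre (future C8) being taken from the chiral pool.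

Step 2
Reactants: 2 (R)-3,7-dimethyl-3-(triethylsilyloxy)octa-1,6-diene
Product: 4 (R)-4-methyl-4-(triethylsilyloxy)hex-5-enal, via secondary ozonide 3 (not isolated)
Conditions: O3 (1 equiv, Sudan Red 7B end point), CH2Cl2, −78 °C; then Me2S, −78 °C → rt
Reagents that add atoms: ozone, [O-][O+]=O
Why: Chemoselective ozonolysis, because the electron-rich trisubstituted alkene reacts much faster than the vinyl group next to the silyloxy-bearing quaternary carbon, and reductive work-up gives the aldehyde without touching the stereocentre.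

Step 3
Reactants: 4 (R)-4-methyl-4-(triethylsilyloxy)hex-5-enal; 5 isopropenylmagnesium bromide
Product: 6 (6R)-2,6-dimethyl-6-(triethylsilyloxy)octa-1,7-dien-3-ol (both C3 epimers)
Conditions: CH2=C(CH3)MgBr, THF, −78 → 0 °C; aq. NH4Cl
Reagents that add atoms: none
Why: Grignard 1,2-addition to the aldehyde, whose new carbinol centre is oxidised away two steps later so that no control is needed.

Step 4
Reactants: 6 (6R)-2,6-dimethyl-6-(triethylsilyloxy)octa-1,7-dien-3-ol
Product: 7 (4R)-2,4-dimethyl-4-(triethylsilyloxy)cyclohex-2-en-1-ol (both C1 epimers)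
Conditions: second-generation Grubbs catalyst (H2IMes)(PCy3)Cl2Ru=CHPh (5 mol %), CH2Cl2, 40 °C
Reagents that add atoms: none
Why: Ring-closing metathesis closes ring B as a six-membered ring with a trisubstituted alkene, the free allylic hydroxyl assisting metathesis at the 1,1-disubstituted alkene and loss of ethylene driving the reaction.

Step 5
Reactants: 7 (4R)-2,4-dimethyl-4-(triethylsilyloxy)cyclohex-2-en-1-ol
Product: 8 (R)-2,4-dimethyl-4-(triethylsilyloxy)cyclohex-2-en-1-one
Conditions: Dess–Martin periodinane, NaHCO3, CH2Cl2, 0 °C → rt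
Reagents that add atoms: none
Why: Buffered Dess–Martin oxidation of the allylic alcohol gives the enone (C5=O, C10=C9, C8 in labdane numbering) without affecting the silyl ether or the stereocentre.

Step 6
Reactants: 8 (R)-2,4-dimethyl-4-(triethylsilyloxy)cyclohex-2-en-1-one; 9 vinylmagnesium bromide; 10 acrolein
Product: 12 (2S,3R,4R)-2-[(1S)-1-hydroxyprop-2-en-1-yl]-2,4-dimethyl-4-(triethylsilyloxy)-3-vinylcyclohexan-1-one, via magnesium enolate 11 (not isolated)
Conditions: CH2=CHMgBr, CuBr·SMe2 (10 mol %), THF, −40 °C; then acrolein, −78 °C; aq. NH4Cl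
Reagents that add atoms: none
Why: In this three-component conjugate addition–aldol sequence the copper-catalysed 1,4-addition of the vinyl group occurs anti to the pseudo-axial C8 silyloxy group (sets C9), and the tetrasubstituted magnesium enolate then adds to acrolein anti to the new C9 vinyl group (sets C10) through a Zimmerman–Traxler chair with the aldehyde vinyl group equatorial (sets C1 as S).

Step 7
Reactants: 12 the aldol of step 6; 13 2-(diethoxyphosphoryl)propanoic acid
Product: 14 2-(diethoxyphosphoryl)propanoate ester of 12 at the (1S)-carbinol (phosphonate α-centre as a mixture)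
Conditions: DCC, DMAP (cat.), CH2Cl2, 0 °C → rt
Reagents that add atoms: none
Why: Steglich esterification at 0 °C acylates the hindered secondary allylic alcohol before retro-aldol cleavage can compete and installs the phosphonate for ring closure, the phosphonate α-centre being inconsequential.

Step 8
Reactants: 14 the phosphonate ester of step 7
Product: 15 (1S)-8α-(triethylsilyloxy)-3,4-seco-13,14,15,16-tetranorlabda-2,4,11-trien-18,1-olide (δ-lactone C18(=O)–O–C1 with C4=C5 in the lactone ring; vinyl groups on C1 and C9)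
Conditions: LiCl, DBU, MeCN, rt → 50 °C
Reagents that add atoms: none
Why: Intramolecular Horner–Wadsworth–Emmons olefination under Masamune–Roush conditions closes the six-membered α,β-unsaturated lactone onto the C5 ketone, the ring enforcing the alkene geometry and no new stereocentre being formed.

Step 9
Reactants: 15 the α,β-unsaturated δ-lactone of step 8
Product: 18 8α-(triethylsilyloxy)-13,14,15,16-tetranorlabda-1,5,11-trien-18-oic acid (4α-CO2H; 4β-CH3; 9β-vinyl; 10β-CH3), via silyl ketene acetal 16 (not isolated), via trimethylsilyl ester 17 (not isolated)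
Conditions: LiN(iPr)2 (LDA), then TMSCl/Et3N, THF/DMPU, −78 → 0 °C; solvent exchange to PhMe, 105 °C; 5% aq. citric acid
Reagents that add atoms: none
Why: LiN(iPr)2 removes the γ-proton at C6 of the α,β-unsaturated lactone and O-silylation gives the extended silyl ketene acetal 16 (C18(OSiMe3)=C4–C5=C6), which on heating undergoes a suprafacial [3,3]-sigmatropic (Ireland–Claisen) shift that exchanges the C1–O bond for the C3–C4 bond and the C1=C2 double bond. The closest known reaction type is the ring-contracting Ireland–Claisen rearrangement of lactone silyl ketene acetals that carry an alkenyl group on the carbinol carbon, combined with the α-selective Claisen rearrangement of ester dienolates. Ring A is closed as a six-membered carbocycle through a boat-like, bicyclo[2.2.2]octane-shaped transition state, the only geometry in which the C1 vinyl group can reach C4 across the lactone. The new quaternary stereocentre C4 is controlled by the C1 carbinol configuration: the vinyl group, cis to the C10 methyl on the lactone ring, delivers C3 to that face of C4 while C18 stays bonded, so the carboxyl group ends α (trans to the C10 methyl) and the C4 methyl β. The step needs γ-deprotonation rather than attack at the carbonyl and C–C bond formation at C4 rather than at C6; the first is secured by the absence of any α-hydrogen and the hindered amide base, the second by the tether, since only C4 is within bonding distance of C3. The surviving C5=C6 double bond is the handle for the later introduction of 5α-H and 6α-OH.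

Step 10
Reactants: 18 the acid of step 9
Product: 19 methyl 8α-(triethylsilyloxy)-13,14,15,16-tetranorlabda-1,5,11-trien-18-oate
Conditions: TMSCHN2, PhMe/MeOH, 0 °C
Reagents that add atoms: (trimethylsilyl)diazomethane, C[Si](C)(C)C=[N+]=[N-]
Why: O-Methylation of the hindered tertiary carboxylic acid with a diazoalkane needs neither base nor attack at the carbonyl and touches no stereocentre.

Step 11
Reactants: 19 the triene methyl ester of step 10
Product: 21 methyl 12-hydroxy-8α-(triethylsilyloxy)-13,14,15,16-tetranorlabda-1,5-dien-18-oate, via B-alkyl-9-BBN adduct 20 (not isolated)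
Conditions: 9-BBN, THF, 0 °C → rt; then 3 M NaOH, 30% H2O2, 0 °C
Reagents that add atoms: hydrogen peroxide, OO
Why: 9-BBN hydroborates the monosubstituted C11=C12 vinyl group far faster than the cis-disubstituted ring-A alkene or the trisubstituted C5=C6 alkene, and alkaline peroxide oxidation gives the anti-Markovnikov primary alcohol.

Step 12
Reactants: 21 the dienyl alcohol of step 11
Product: 22 methyl 12-hydroxy-8α-(triethylsilyloxy)-13,14,15,16-tetranorlabd-5-en-18-oate
Conditions: H2 (1 atm), palladium on carbon (Pd/C, 5%), EtOAc, rt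
Reagents that add atoms: none
Why: Heterogeneous hydrogenation saturates the disubstituted C1=C2 alkene, whereas the trisubstituted C5=C6 alkene flanked by the quaternary carbons C4 and C10 is too hindered to be reduced under these mild conditions.

Step 13
Reactants: 22 the Δ5 alcohol of step 12
Product: 24 methyl 6α,12-dihydroxy-8α-(triethylsilyloxy)-13,14,15,16-tetranorlabdan-18-oate, via C6 alkylborane 23 (not isolated)
Conditions: BH3·THF (excess), THF, 0 → 40 °C; then 3 M NaOH, 30% H2O2, 0 °C → rt
Reagents that add atoms: hydrogen peroxide, OO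
Why: Hydroboration–oxidation places boron on the less substituted C6 and adds H and B syn from the α-face, opposite the axial β-methyl groups on C4, C8 and C10, which sets 5α-H (trans ring fusion) and 6α-OH in one operation while the hindered tertiary ester is left intact.

Step 14
Reactants: 24 the diol of step 13
Product: 25 methyl 6α-hydroxy-12-iodo-8α-(triethylsilyloxy)-13,14,15,16-tetranorlabdan-18-oate
Conditions: I2, PPh3, imidazole, CH2Cl2, 0 °C
Reagents that add atoms: iodine, II
Why: Appel-type iodination (Garegg–Samuelsson conditions) converts the unhindered primary alcohol selectively, since the secondary 6α-hydroxyl next to the ring fusion reacts much more slowly.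

Step 15
Reactants: 25 the iodo alcohol of step 14
Product: 26 methyl 12-iodo-6α,8α-bis(triethylsilyloxy)-13,14,15,16-tetranorlabdan-18-oate
Conditions: TESOTf, 2,6-lutidine, CH2Cl2, −78 °C
Reagents that add atoms: triethylsilyl triflate, CC[Si](CC)(CC)OS(=O)(=O)C(F)(F)F
Why: Silylation of the secondary alcohol gives the aprotic iodide needed for zinc insertion and affects no stereocentre.

**Fragment 2 (steps 16–25)**

Step 16
Reactants: 27 2-bromoacrolein
Product: 28 rac-2-(1-bromoethenyl)oxirane
Conditions: Me3S+ I−, KOtBu, DMSO/THF, 0 °C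
Reagents that add atoms: trimethylsulfonium iodide, C[S+](C)C.[I-]
Why: Corey–Chaykovsky epoxidation, in which the sulfonium ylide adds 1,2 to the enal carbonyl and closes the epoxide to give the racemic vinyl epoxide.

Step 17
Reactants: 28 rac-2-(1-bromoethenyl)oxirane
Product: 29 (S)-2-(1-bromoethenyl)oxirane
Conditions: (R,R)-(salen)Co(OAc) (trivalent cobalt; salen = N,N′-bis(3,5-di-tert-butylsalicylidene)-1,2-cyclohexanediamine dianion; 0.5 mol %), H2O (0.55 equiv), THF, 0 °C → rt; distillation
Reagents that add atoms: none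
Why: Jacobsen hydrolytic kinetic resolution of a terminal epoxide, the catalyst enantiomer being chosen so that the (R)-epoxide is hydrolysed and the (S)-epoxide (future C14) is recovered by distillation from the diol.

Step 18
Reactants: 30 tert-butyl(but-3-yn-1-yloxy)dimethylsilane; 29 (S)-2-(1-bromoethenyl)oxirane
Product: 33 (3S,5E)-2-bromo-8-(tert-butyldimethylsilyloxy)-6-methylocta-1,5-dien-3-ol, via alkenylalane 31 (not isolated), via lithium alanate 32 (not isolated)
Conditions: Me3Al (2 equiv), Cp2ZrCl2 (0.25 equiv), CH2Cl2, 0 °C → rt; volatiles removed; THF, n-BuLi, −78 °C; then 29, −78 → 0 °C; aq. KNaC4H4O6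
Reagents that add atoms: trimethylaluminium, C[Al](C)C
Why: Zirconium-catalysed syn-methylalumination of the terminal alkyne fixes the E-trisubstituted alkene, and the derived lithium alanate opens the terminal epoxide at its CH2 carbon with retention at the carbinol carbon to give the (S)-homoallylic alcohol.

Step 19
Reactants: 33 the silyl ether of step 18
Product: 34 (3E,6S)-7-bromo-3-methylocta-3,7-diene-1,6-diol
Conditions: CSA (10 mol %), MeOH, 0 °C → rt
Reagents that add atoms: none
Why: Acid-catalysed methanolysis removes the primary TBS ether without affecting the bromoallylic alcohol or the alkenes.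

Step 20
Reactants: 34 the diol of step 19
Product: 35 (3E,6S)-7-bromo-6-hydroxy-3-methylocta-3,7-dienoic acid
Conditions: TEMPO (20 mol %), PhI(OAc)2 (2.5 equiv), MeCN/H2O (1:1), rt
Reagents that add atoms: water, O
Why: Oxoammonium (TEMPO/PhI(OAc)2) oxidation in aqueous acetonitrile takes the primary alcohol to the carboxylic acid while the more hindered, electron-poor secondary bromoallylic alcohol is left, and the near-neutral medium keeps the β,γ-double bond out of conjugation.

Step 21
Reactants: 35 the hydroxy acid of step 20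
Product: 36 methyl (3E,6S)-7-bromo-6-hydroxy-3-methylocta-3,7-dienoate
Conditions: TMSCHN2, PhMe/MeOH, 0 °C
Reagents that add atoms: (trimethylsilyl)diazomethane, C[Si](C)(C)C=[N+]=[N-]
Why: Diazoalkane esterification under neutral conditions gives the methyl ester without isomerising the β,γ-unsaturated system.

Step 22
Reactants: 36 the hydroxy ester of step 21
Product: 37 methyl 2-[(2S,3S)-3-[(2S)-3-bromo-2-hydroxybut-3-en-1-yl]-2-methyloxiran-2-yl]acetate
Conditions: L-fructose-derived Shi ketone (ent-Shi ketone, 0.3 equiv), Oxone (2KHSO5·KHSO4·K2SO4), K2CO3, Bu4NHSO4, MeCN/dimethoxymethane/aq. Na2B4O7 buffer (pH 10.5), 0 °C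
Reagents that add atoms: potassium peroxymonosulfate (Oxone), [K+].[O-]S(=O)(=O)OO
Why: In this Shi epoxidation the chiral dioxirane attacks the E-trisubstituted alkene through the spiro transition state on the face that gives the (S,S)-epoxide (this ketone is the enantiomer of the one that gives (R,R)-epoxides) while the electron-poor bromoalkene is inert, which sets C1′ and, after the later inversion, C2′.

Step 23
Reactants: 37 the epoxy alcohol of step 22
Product: 38 methyl 2-[(2S,3S)-3-[(2S)-3-bromo-2-(methylsulfonyloxy)but-3-en-1-yl]-2-methyloxiran-2-yl]acetate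
Conditions: MsCl, Et3N, CH2Cl2, −20 °C
Reagents that add atoms: methanesulfonyl chloride, CS(=O)(=O)Cl
Why: Mesylation of the secondary alcohol proceeds with retention, and the electron-withdrawing bromovinyl group suppresses ionisation so that the 2-bromoallylic mesylate is a clean SN2 electrophile.

Step 24
Reactants: 38 the epoxy mesylate of step 23
Product: 40 (4R,5S)-5-[(2S)-3-bromo-2-(methylsulfonyloxy)but-3-en-1-yl]-4-hydroperoxy-4-methyloxolan-2-one, via hydroperoxy hydroxy ester 39 (not isolated)
Conditions: anhydrous H2O2 in Et2O (excess), H3PMo12O40 (5 mol %), rt; then CSA (cat.), CH2Cl2, 4 Å MS, rt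
Reagents that add atoms: hydrogen peroxide, OO
Why: Acid-catalysed opening of the trisubstituted epoxide by hydrogen peroxide occurs at the tertiary carbon with inversion to give the anti β-hydroxy hydroperoxide 39, whose secondary hydroxyl then lactonises onto the methyl ester, and this anti relationship of the two oxygens is what makes the later lactone–dioxane fusion trans.

Step 25
Reactants: 40 the hydroperoxy lactone of step 24
Product: 41 (1R,4R,6S)-4-(1-bromoethenyl)-1-methyl-2,3,7-trioxabicyclo[4.3.0]nonan-8-one (trans-fused; fragment 2)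
Conditions: Cs2CO3 (1.2 equiv), DMF, 0 °C → rt
Reagents that add atoms: none
Why: Intramolecular alkylation of the hydroperoxide (6-exo-tet SN2) at the mesylate-bearing carbon closes the 1,2-dioxane with inversion, turning the (S)-mesylate into the (R)-configured C14 and completing the trans-fused bicycle encoded in 40.

**Union and end game (steps 26–27)**

Step 26
Reactants: 26 methyl 12-iodo-6α,8α-bis(triethylsilyloxy)-13,14,15,16-tetranorlabdan-18-oate; 41 the bromovinyl peroxy-lactone (fragment 2)
Product: 43 6,8-bis-O-triethylsilyl ether of the target, via alkylzinc iodide 42 (not isolated)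
Conditions: Zn dust (activated with 1,2-dibromoethane and TMSCl), LiCl, THF, 35 °C; then 41, Pd-PEPPSI-IPr, (IPr)(3-chloropyridine)PdCl2 (divalent palladium precatalyst, 3 mol %), THF/NMP, rt
Reagents that add atoms: none
Why: LiCl-assisted zinc insertion into the primary iodide followed by Negishi sp3–sp2 coupling with the alkenyl bromide under a phosphine-free NHC–palladium catalyst joins C12 to C13 under neutral conditions that the β-peroxy lactone should tolerate, and no stereocentre is involved.

Step 27
Reactants: 43 the bis-silyl ether of step 26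
Product: 44 CNP0162504.1 (target)
Conditions: HF·pyridine, pyridine/THF, 0 °C → rt
Reagents that add atoms: none
Why: Buffered fluoride cleavage of the secondary and tertiary triethylsilyl ethers liberates the 6α- and 8α-hydroxyls without the basic or reducing conditions that would trigger Kornblum–DeLaMare-type or reductive loss of the peroxide.

## Compound list

1 | (R)-(−)-linalool, (3R)-3,7-dimethylocta-1,6-dien-3-ol | C=C[C@](C)(O)CCC=C(C)C | starting material
2 | (R)-3,7-dimethyl-3-(triethylsilyloxy)octa-1,6-diene | C=C[C@](C)(O[Si](CC)(CC)CC)CCC=C(C)C | intermediate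
3 | 3,3-dimethyl-5-[(3R)-3-methyl-3-(triethylsilyloxy)pent-4-enyl]-1,2,4-trioxolane (secondary ozonide) | C=C[C@](C)(O[Si](CC)(CC)CC)CCC1OOC(C)(C)O1 | intermediate (not isolated)
4 | (R)-4-methyl-4-(triethylsilyloxy)hex-5-enal | C=C[C@](C)(O[Si](CC)(CC)CC)CCC=O | intermediate
5 | isopropenylmagnesium bromide | CC(=C)[Mg]Br | starting material
6 | (6R)-2,6-dimethyl-6-(triethylsilyloxy)octa-1,7-dien-3-ol (both C3 epimers) | C=C[C@](C)(O[Si](CC)(CC)CC)CCC(O)C(C)=C | intermediate
7 | (4R)-2,4-dimethyl-4-(triethylsilyloxy)cyclohex-2-en-1-ol (both C1 epimers) | CC1=C[C@](C)(O[Si](CC)(CC)CC)CCC1O | intermediate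
8 | (R)-2,4-dimethyl-4-(triethylsilyloxy)cyclohex-2-en-1-one | CC1=C[C@](C)(O[Si](CC)(CC)CC)CCC1=O | intermediate
9 | vinylmagnesium bromide | C=C[Mg]Br | starting material
10 | acrolein | C=CC=O | starting material
11 | bromomagnesium enolate of the 1,4-adduct (C5–O–Mg, C5=C10; 9β-vinyl trans to 8α-OTES) | C=C[C@@H]1C(C)=C(O[Mg]Br)CC[C@@]1(C)O[Si](CC)(CC)CC | intermediate (not isolated)
12 | (2S,3R,4R)-2-[(1S)-1-hydroxyprop-2-en-1-yl]-2,4-dimethyl-4-(triethylsilyloxy)-3-vinylcyclohexan-1-one | C=C[C@@H]1[C@@](C)([C@@H](O)C=C)C(=O)CC[C@@]1(C)O[Si](CC)(CC)CC | intermediate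
13 | 2-(diethoxyphosphoryl)propanoic acid | CCOP(=O)(OCC)C(C)C(=O)O | starting material
14 | 2-(diethoxyphosphoryl)propanoate of 12 at the (1S)-carbinol | C=C[C@@H]1[C@@](C)([C@@H](OC(=O)C(C)P(=O)(OCC)OCC)C=C)C(=O)CC[C@@]1(C)O[Si](CC)(CC)CC | intermediate
15 | (1S)-8α-(triethylsilyloxy)-3,4-seco-13,14,15,16-tetranorlabda-2,4,11-trien-18,1-olide | C=C[C@@H]1[C@@]2(C)[C@H](C=C)OC(=O)C(C)=C2CC[C@@]1(C)O[Si](CC)(CC)CC | intermediate
16 | extended trimethylsilyl ketene acetal of 15 (C18(OSiMe3)=C4, C5=C6) | C=C[C@@H]1[C@@]2(C)[C@H](C=C)OC(O[Si](C)(C)C)=C(C)C2=CC[C@@]1(C)O[Si](CC)(CC)CC | intermediate (not isolated)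
17 | trimethylsilyl 8α-(triethylsilyloxy)-13,14,15,16-tetranorlabda-1,5,11-trien-18-oate | C=C[C@@H]1[C@@]2(C)C=CC[C@@](C)(C(=O)O[Si](C)(C)C)C2=CC[C@@]1(C)O[Si](CC)(CC)CC | intermediate (not isolated)
18 | 8α-(triethylsilyloxy)-13,14,15,16-tetranorlabda-1,5,11-trien-18-oic acid | C=C[C@@H]1[C@@]2(C)C=CC[C@@](C)(C(=O)O)C2=CC[C@@]1(C)O[Si](CC)(CC)CC | intermediate
19 | methyl 8α-(triethylsilyloxy)-13,14,15,16-tetranorlabda-1,5,11-trien-18-oate | C=C[C@@H]1[C@@]2(C)C=CC[C@@](C)(C(=O)OC)C2=CC[C@@]1(C)O[Si](CC)(CC)CC | intermediate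
20 | 12-(9-borabicyclo[3.3.1]nonan-9-yl) adduct of 19 | B1(C2CCCC1CCC2)CC[C@@H]1[C@@]2(C)C=CC[C@@](C)(C(=O)OC)C2=CC[C@@]1(C)O[Si](CC)(CC)CC | intermediate (not isolated)
21 | methyl 12-hydroxy-8α-(triethylsilyloxy)-13,14,15,16-tetranorlabda-1,5-dien-18-oate | OCC[C@@H]1[C@@]2(C)C=CC[C@@](C)(C(=O)OC)C2=CC[C@@]1(C)O[Si](CC)(CC)CC | intermediate
22 | methyl 12-hydroxy-8α-(triethylsilyloxy)-13,14,15,16-tetranorlabd-5-en-18-oate | OCC[C@@H]1[C@@]2(C)CCC[C@@](C)(C(=O)OC)C2=CC[C@@]1(C)O[Si](CC)(CC)CC | intermediate
23 | 6α-boryl-5α-H adduct of 22 (drawn as the monoalkylborane) | OCC[C@@H]1[C@@]2(C)CCC[C@@](C)(C(=O)OC)[C@@H]2[C@@H](B)C[C@@]1(C)O[Si](CC)(CC)CC | intermediate (not isolated)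
24 | methyl 6α,12-dihydroxy-8α-(triethylsilyloxy)-13,14,15,16-tetranorlabdan-18-oate | OCC[C@@H]1[C@@]2(C)CCC[C@@](C)(C(=O)OC)[C@@H]2[C@@H](O)C[C@@]1(C)O[Si](CC)(CC)CC | intermediate
25 | methyl 6α-hydroxy-12-iodo-8α-(triethylsilyloxy)-13,14,15,16-tetranorlabdan-18-oate | ICC[C@@H]1[C@@]2(C)CCC[C@@](C)(C(=O)OC)[C@@H]2[C@@H](O)C[C@@]1(C)O[Si](CC)(CC)CC | intermediate
26 | methyl 12-iodo-6α,8α-bis(triethylsilyloxy)-13,14,15,16-tetranorlabdan-18-oate | ICC[C@@H]1[C@@]2(C)CCC[C@@](C)(C(=O)OC)[C@@H]2[C@@H](O[Si](CC)(CC)CC)C[C@@]1(C)O[Si](CC)(CC)CC | intermediate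
27 | 2-bromoacrolein (2-bromoprop-2-enal) | C=C(Br)C=O | starting material
28 | rac-2-(1-bromoethenyl)oxirane | C=C(Br)C1CO1 | intermediate
29 | (S)-2-(1-bromoethenyl)oxirane | C=C(Br)[C@@H]1CO1 | intermediate
30 | tert-butyl(but-3-yn-1-yloxy)dimethylsilane | C#CCCO[Si](C)(C)C(C)(C)C | starting material
31 | (E)-[4-(tert-butyldimethylsilyloxy)-2-methylbut-1-en-1-yl]dimethylalane | C[Al](C)/C=C(\C)CCO[Si](C)(C)C(C)(C)C | intermediate (not isolated)
32 | lithium butyl[(E)-4-(tert-butyldimethylsilyloxy)-2-methylbut-1-en-1-yl]dimethylalanate | [Li+].CCCC[Al-](C)(C)/C=C(\C)CCO[Si](C)(C)C(C)(C)C | intermediate (not isolated)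
33 | (3S,5E)-2-bromo-8-(tert-butyldimethylsilyloxy)-6-methylocta-1,5-dien-3-ol | C=C(Br)[C@@H](O)C/C=C(\C)CCO[Si](C)(C)C(C)(C)C | intermediate
34 | (3E,6S)-7-bromo-3-methylocta-3,7-diene-1,6-diol | C=C(Br)[C@@H](O)C/C=C(\C)CCO | intermediate
35 | (3E,6S)-7-bromo-6-hydroxy-3-methylocta-3,7-dienoic acid | C=C(Br)[C@@H](O)C/C=C(\C)CC(=O)O | intermediate
36 | methyl (3E,6S)-7-bromo-6-hydroxy-3-methylocta-3,7-dienoate | C=C(Br)[C@@H](O)C/C=C(\C)CC(=O)OC | intermediate
37 | methyl 2-[(2S,3S)-3-[(2S)-3-bromo-2-hydroxybut-3-en-1-yl]-2-methyloxiran-2-yl]acetate | C=C(Br)[C@@H](O)C[C@@H]1O[C@@]1(C)CC(=O)OC | intermediate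
38 | methyl 2-[(2S,3S)-3-[(2S)-3-bromo-2-(methylsulfonyloxy)but-3-en-1-yl]-2-methyloxiran-2-yl]acetate | C=C(Br)[C@@H](OS(C)(=O)=O)C[C@@H]1O[C@@]1(C)CC(=O)OC | intermediate
39 | methyl (3R,4S,6S)-7-bromo-3-hydroperoxy-4-hydroxy-3-methyl-6-(methylsulfonyloxy)oct-7-enoate | C=C(Br)[C@@H](OS(C)(=O)=O)C[C@H](O)[C@](C)(OO)CC(=O)OC | intermediate (not isolated)
40 | (4R,5S)-5-[(2S)-3-bromo-2-(methylsulfonyloxy)but-3-en-1-yl]-4-hydroperoxy-4-methyloxolan-2-one | C=C(Br)[C@@H](OS(C)(=O)=O)C[C@@H]1OC(=O)C[C@@]1(C)OO | intermediate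
41 | (1R,4R,6S)-4-(1-bromoethenyl)-1-methyl-2,3,7-trioxabicyclo[4.3.0]nonan-8-one (trans-fused; fragment 2) | C=C(Br)[C@H]1C[C@@H]2OC(=O)C[C@@]2(C)OO1 | intermediate
42 | alkylzinc iodide from 26 (C12–ZnI) | I[Zn]CC[C@@H]1[C@@]2(C)CCC[C@@](C)(C(=O)OC)[C@@H]2[C@@H](O[Si](CC)(CC)CC)C[C@@]1(C)O[Si](CC)(CC)CC | intermediate (not isolated)
43 | 6,8-bis-O-triethylsilyl ether of the target | C=C(CC[C@@H]1[C@@]2(C)CCC[C@@](C)(C(=O)OC)[C@@H]2[C@@H](O[Si](CC)(CC)CC)C[C@@]1(C)O[Si](CC)(CC)CC)[C@H]1C[C@@H]2OC(=O)C[C@@]2(C)OO1 | intermediate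
44 | CNP0162504.1: methyl 6α,8α-dihydroxy-labd-13(16)-en-18-oate carrying at C13 the (1R,4R,6S)-1-methyl-8-oxo-2,3,7-trioxabicyclo[4.3.0]nonan-4-yl unit | C=C(CC[C@@H]1[C@@]2(C)CCC[C@@](C)(C(=O)OC)[C@@H]2[C@@H](O)C[C@@]1(C)O)[C@H]1C[C@@H]2OC(=O)C[C@@]2(C)OO1 | target

## Step count and risk

Total step count: 27.
Longest linear sequence: 17 steps (steps 1–15, then 26 and 27); fragment 2 takes 10 steps (16–25) before the union.

**Steps most likely to fail**

1. Step 9 (key step). What may go wrong: the boat-like transition state may not be reached before the silyl ketene acetal is lost by desilylation or by ionisation of the allylic C1–O bond, or γ-deprotonation may be incomplete.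
Fallback (sets out from 8, returns at 22): the same C3–C4 bond is made by intramolecular SN2 alkylation of an extended ester enolate instead of a sigmatropic shift. Enone 8 is converted as in step 6 into enolate 11, which is trapped with 1-chloro-3-iodopropane (HMPA, −40 → 0 °C) anti to the C9 vinyl group to give the 10-(3-chloropropyl) ketone F1. Addition of the lithium enolate of methyl propanoate (CeCl3, THF, −78 °C) gives the β-hydroxy ester F2, and dehydration (SOCl2, pyridine, 0 °C) gives the unsaturated ester F3 (its conjugated isomer leads to the same enolate). LiN(iPr)2/HMPA with NaI then generates the extended enolate, whose α-carbon C4 displaces the primary chloride (6-exo-tet) to give the ring-A-saturated diene ester F4. Hydroboration of the C9 vinyl group of F4 with 9-BBN and alkaline H2O2 gives alcohol 22, so steps 7–12 are bypassed. The C4 configuration would then rest on conformational control (ester turned away from the C10 quaternary centre) and would have to be checked.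

2. Step 26. What may go wrong: zerovalent palladium or the organozinc may insert into or reduce the O–O bond, or the alkenylpalladium intermediate may eliminate the allylic peroxy oxygen, before transmetalation occurs.
Fallback (sets out from 36 and 26, returns at 43): the C12–C13 bond is made before any O–O bond exists. Alkylzinc iodide 42 is coupled under the same palladium catalysis with hydroxy ester 36 to give the coupled hydroxy ester F5. Shi epoxidation with the same L-fructose-derived ketone (the trisubstituted alkene reacting before the 1,1-disubstituted one) gives the epoxy alcohol F6. Mesylation at −40 °C gives the allylic mesylate F7, which is used at once. H2O2/H3PMo12O40 and then CSA give, through the hydroperoxy hydroxy ester F8, the hydroperoxy lactone F9, and Cs2CO3 in DMF closes the dioxane to give 43. The price is a more labile, non-brominated allylic mesylate, which is why this order is the fallback.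

3. Step 25. What may go wrong: elimination of the mesylate or attack of the hydroperoxide anion on the lactone carbonyl may outrun the 6-exo displacement, which has to build a trans-fused bicycle on a preformed five-membered ring.
Fallback (sets out from 38, returns at 41): the order of the two ring closures is inverted so that the dioxane forms on a flexible chain. The epoxide opening of 38 is stopped before lactonisation (H2O2, H3PMo12O40, Et2O, 0 °C, NaHCO3 work-up) and 39 is isolated. Cs2CO3 in DMF then closes the monocyclic 1,2-dioxane hydroxy ester F10 by the same SN2 inversion, and CSA (cat.) in CH2Cl2 closes the trans-fused γ-lactone to give 41.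

Further compounds
F1 | step 9 | 2-(3-chloropropyl)-2,4-dimethyl-4-(triethylsilyloxy)-3-vinylcyclohexan-1-one (chloropropyl trans to vinyl, vinyl trans to OTES) | C=C[C@@H]1[C@@](C)(CCCCl)C(=O)CC[C@@]1(C)O[Si](CC)(CC)CC
F2 | step 9 | methyl 2-[2-(3-chloropropyl)-1-hydroxy-2,4-dimethyl-4-(triethylsilyloxy)-3-vinylcyclohexyl]propanoate (mixture at the two new centres) | C=C[C@@H]1[C@@](C)(CCCCl)C(O)(C(C)C(=O)OC)CC[C@@]1(C)O[Si](CC)(CC)CC
F3 | step 9 | methyl 2-[6-(3-chloropropyl)-4,6-dimethyl-4-(triethylsilyloxy)-5-vinylcyclohex-1-en-1-yl]propanoate | C=C[C@@H]1[C@@](C)(CCCCl)C(C(C)C(=O)OC)=CC[C@@]1(C)O[Si](CC)(CC)CC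
F4 | step 9 | methyl 8α-(triethylsilyloxy)-13,14,15,16-tetranorlabda-5,11-dien-18-oate | C=C[C@@H]1[C@@]2(C)CCC[C@@](C)(C(=O)OC)C2=CC[C@@]1(C)O[Si](CC)(CC)CC
F5 | step 26 | coupled hydroxy ester: C12–C13 linked bis(triethylsilyl) core with (14S)-hydroxyl, (E)-C1′=C2′ alkene and C4′ methyl ester | C=C(CC[C@@H]1[C@@]2(C)CCC[C@@](C)(C(=O)OC)[C@@H]2[C@@H](O[Si](CC)(CC)CC)C[C@@]1(C)O[Si](CC)(CC)CC)[C@@H](O)C/C=C(\C)CC(=O)OC
F6 | step 26 | (1′S,2′S)-epoxide of F5 | C=C(CC[C@@H]1[C@@]2(C)CCC[C@@](C)(C(=O)OC)[C@@H]2[C@@H](O[Si](CC)(CC)CC)C[C@@]1(C)O[Si](CC)(CC)CC)[C@@H](O)C[C@@H]1O[C@@]1(C)CC(=O)OC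
F7 | step 26 | 14-methanesulfonate of F6 | C=C(CC[C@@H]1[C@@]2(C)CCC[C@@](C)(C(=O)OC)[C@@H]2[C@@H](O[Si](CC)(CC)CC)C[C@@]1(C)O[Si](CC)(CC)CC)[C@@H](OS(C)(=O)=O)C[C@@H]1O[C@@]1(C)CC(=O)OC
F8 | step 26 | 2′-hydroperoxy-1′-hydroxy methyl ester from F7 | C=C(CC[C@@H]1[C@@]2(C)CCC[C@@](C)(C(=O)OC)[C@@H]2[C@@H](O[Si](CC)(CC)CC)C[C@@]1(C)O[Si](CC)(CC)CC)[C@@H](OS(C)(=O)=O)C[C@H](O)[C@](C)(OO)CC(=O)OC
F9 | step 26 | 2′-hydroperoxy γ-lactone 14-mesylate | C=C(CC[C@@H]1[C@@]2(C)CCC[C@@](C)(C(=O)OC)[C@@H]2[C@@H](O[Si](CC)(CC)CC)C[C@@]1(C)O[Si](CC)(CC)CC)[C@@H](OS(C)(=O)=O)C[C@@H]1OC(=O)C[C@@]1(C)OO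
F10 | step 25 | methyl 2-[(3R,4S,6R)-6-(1-bromoethenyl)-4-hydroxy-3-methyl-1,2-dioxan-3-yl]acetate | C=C(Br)[C@H]1C[C@H](O)[C@@](C)(CC(=O)OC)OO1
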